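The route rests on cutting the 1,2-dioxolane (ring O1–O2–C3–C4–C5; C3 carries the acetic acid arm, C5 the chain) into a C3–O2–O1 peroxycarbenium unit and a C4=C5 alkene. The feature exploited is that C5 is fully substituted and can hold a tertiary cation while C3 can be delivered as a ketone-derived peroxycarbenium ion. One operation forms the C3–C4 and O1–C5 bonds, closes the ring and creates both quaternary centres. The precursors are the triethylsilylperoxy methyl ketal of silyl-protected 4-hydroxybutan-2-one and (R)-2,4-dimethyldodeca-1,11-diene, each made in three steps; the spared terminal alkene later becomes the phenyldiene and the silyloxyethyl arm the acid.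

Key step: step 7

Remark on the chemistry: the chain is numbered on from the ring as C6, C7 (methyl-bearing, R) up to C17 (phenyl-bearing), the target being 3S,5R,7R; (S)-3-bromo-2-methylpropan-1-ol, 7-bromohept-1-ene and isopropenylmagnesium bromide (THF solution) are assumed to be purchasable.

Step 1
Reactants: 1 7-bromohept-1-ene; 2 (S)-3-bromo-2-methylpropan-1-ol
Product: 5 (R)-2-methyldec-9-en-1-ol, via hept-6-enylmagnesium bromide 3 (not isolated), via chloromagnesium (S)-3-bromo-2-methylpropoxide 4 (not isolated)
Conditions: 1, Mg, THF, 40 °C (gives 3); separately 2, MeMgCl (1.0 equiv), THF, −40 °C (gives 4); then Li2CuCl4 (5 mol%), 3 (1.5 equiv), −78 °C to rt; 1 M HCl work-up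
Reagents that add atoms: none
Why: Copper-catalysed alkyl–alkyl cross-coupling of a primary Grignard reagent with a primary bromide (Kochi coupling) tolerates a hydroxyl group masked as its magnesium alkoxide, and the stereocentre, one carbon away from the reacting CH2Br, is untouched, so the S descriptor becomes R only through the change in CIP priorities.

Step 2
Reactants: 5 (R)-2-methyldec-9-en-1-ol
Product: 6 (R)-2-methyldec-9-en-1-yl 4-methylbenzenesulfonate
Conditions: TsCl, Et3N, DMAP (cat.), CH2Cl2, 0 °C to rt
Reagents that add atoms: 4-toluenesulfonyl chloride, Cc1ccc(cc1)S(=O)(=O)Cl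
Why: Sulfonylation of a primary alcohol breaks no bond at the stereocentre and turns C6 into an electrophile.

Step 3
Reactants: 6 (R)-2-methyldec-9-en-1-yl 4-methylbenzenesulfonate; 7 prop-1-en-2-ylmagnesium bromide (isopropenylmagnesium bromide)
Product: 8 (R)-2,4-dimethyldodeca-1,11-diene
Conditions: 7 (2.5 equiv, THF solution), CuI (10 mol%), THF, 0 °C to rt
Reagents that add atoms: none
Why: CuI-catalysed cross-coupling of an alkenyl Grignard reagent with a primary tosylate (SN2 displacement through an organocuprate) attaches the isopropenyl group to C6 without touching the neighbouring stereocentre or the terminal vinyl group.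

Step 4
Reactants: 9 3-methylbut-3-en-1-ol
Product: 10 tert-butyl[(3-methylbut-3-en-1-yl)oxy]diphenylsilane
Conditions: TBDPSCl, imidazole, CH2Cl2, 0 °C to rt
Reagents that add atoms: tert-butylchlorodiphenylsilane, CC(C)(C)[Si](Cl)(c1ccccc1)c1ccccc1
Why: Standard silylation of a primary alcohol; the TBDPS group is chosen because it should withstand ozone, SnCl4 at low temperature and the later basic olefination, and it supplies a UV handle for the isomer separation after step 7.

Step 5
Reactants: 10 tert-butyl[(3-methylbut-3-en-1-yl)oxy]diphenylsilane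
Product: 12 tert-butyl(3-hydroperoxy-3-methoxybutoxy)diphenylsilane (racemic), via carbonyl oxide 11 (not isolated)
Conditions: O3, CH2Cl2/MeOH (1:1), −78 °C; N2 purge; chromatography
Reagents that add atoms: ozone, [O-][O+]=O; methanol, CO
Why: Ozonolysis in methanol (Criegee mechanism) cleaves the 1,1-disubstituted alkene into formaldehyde and the more substituted carbonyl oxide 11, which methanol traps as the hydroperoxy ketal; the new ketal centre is racemic and is erased on ionisation in step 7.

Step 6
Reactants: 12 tert-butyl(3-hydroperoxy-3-methoxybutoxy)diphenylsilane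
Product: 13 tert-butyl{3-methoxy-3-[(triethylsilyl)peroxy]butoxy}diphenylsilane (racemic; the triethylsilylperoxy methyl ketal of 4-(tert-butyldiphenylsilyloxy)butan-2-one)
Conditions: Et3SiOTf, Et3N, CH2Cl2, −78 to 0 °C
Reagents that add atoms: triethylsilyl trifluoromethanesulfonate, CC[Si](CC)(CC)OS(=O)(=O)C(F)(F)F
Why: O-Silylation of the hydroperoxide with a silyl triflate and an amine base caps the acidic OOH group, so that the Lewis acid of step 7 ionises only the C–OMe bond.

Step 7
Reactants: 13 tert-butyl{3-methoxy-3-[(triethylsilyl)peroxy]butoxy}diphenylsilane; 8 (R)-2,4-dimethyldodeca-1,11-diene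
Product: 16 tert-butyl{2-[(3R,5R)-3,5-dimethyl-5-[(2R)-2-methyldec-9-en-1-yl]-1,2-dioxolan-3-yl]ethoxy}diphenylsilane, via peroxycarbenium ion 14 (not isolated), via tertiary C5 carbocation 15 (not isolated)
Conditions: 13 (1.3 equiv), 8, SnCl4 (1.1 equiv), CH2Cl2, −78 °C; aq. NaHCO3 quench; flash chromatography (removes the 3,5-cis pair), then preparative HPLC on silica for the two trans isomers
Reagents that add atoms: none
Why: SnCl4 removes the methoxy group of 13 to give the acyclic peroxycarbenium ion 14, the CH2 end of the 1,1-disubstituted alkene of 8 adds to its cationic carbon in the Markovnikov sense (C3–C4 bond) to give the tertiary C5 cation 15, and the silylated distal peroxide oxygen then captures C5 (O1–C5 bond) with loss of the triethylsilyl group. The closest known reaction type is this transformation itself, the Lewis-acid-mediated [3+2] annulation of peroxycarbenium ions from silylperoxy ketals with alkenes, for which 1,1-disubstituted alkenes are established partners. The dioxolane (ring O1–O2–C3–C4–C5) closes by intramolecular collapse of an oxygen nucleophile onto a carbocation, a five-membered cation capture in which no ring π bond is broken, so no exo/endo stereoelectronic barrier arises. C3 is fixed in the C–C bond formation on a planar cation whose faces the remote C7 centre cannot distinguish, and C5 in the ring closure, where only a mild steric preference for placing the silyloxyethyl arm and the branched chain on opposite ring faces operates; nothing in the substrates fixes the absolute sense, so all four C3/C5 isomers should form and 16 has to be isolated by chromatography, the TBDPS chromophore serving detection. The selectivity the step truly needs is chemo- and regioselectivity, namely reaction at the 1,1-disubstituted alkene through its CH2 end and not at the terminal vinyl group, and this is secured by the tertiary instead of secondary cation that results. The TBDPS ether and the monosubstituted alkene should be inert to SnCl4 at −78 °C.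

Step 8
Reactants: 16 tert-butyl{2-[(3R,5R)-3,5-dimethyl-5-[(2R)-2-methyldec-9-en-1-yl]-1,2-dioxolan-3-yl]ethoxy}diphenylsilane
Product: 18 (8R)-9-[(3R,5R)-5-{2-[(tert-butyldiphenylsilyl)oxy]ethyl}-3,5-dimethyl-1,2-dioxolan-3-yl]-8-methylnonanal, via secondary ozonide 17 (not isolated)
Conditions: O3, CH2Cl2, −78 °C (Sudan red 7B end-point); then PPh3 (1.2 equiv), −78 °C to rt
Reagents that add atoms: ozone, [O-][O+]=O
Why: Ozonolysis of the only remaining C=C bond followed by phosphine reduction of the ozonide; the fully substituted dialkyl peroxide and the silyl ether are inert to ozone at −78 °C, and the hindered dioxolane should be reduced by PPh3 far more slowly than the ozonide.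

Step 9
Reactants: 18 (8R)-9-[(3R,5R)-5-{2-[(tert-butyldiphenylsilyl)oxy]ethyl}-3,5-dimethyl-1,2-dioxolan-3-yl]-8-methylnonanal; 19 diethyl [(E)-3-phenylprop-2-en-1-yl]phosphonate (diethyl cinnamylphosphonate)
Product: 21 tert-butyl{2-[(3R,5R)-3,5-dimethyl-5-[(2R,9E,11E)-2-methyl-12-phenyldodeca-9,11-dien-1-yl]-1,2-dioxolan-3-yl]ethoxy}diphenylsilane, via lithiated phosphonate 20 (not isolated)
Conditions: 19 (1.5 equiv), LiN(SiMe3)2 (1.4 equiv), THF, −78 °C; then 18, −78 °C to rt; chromatography (AgNO3-impregnated silica if a 9Z isomer is present)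
Reagents that add atoms: none
Why: Horner–Wadsworth–Emmons olefination with a semi-stabilised allylic phosphonate anion favours the E geometry at the new C14=C15 bond while the cinnamyl double bond keeps its E geometry, and the dioxolane has no hydrogen on C3 or C5, so base cannot trigger Kornblum–DeLaMare fragmentation.

Step 10
Reactants: 21 tert-butyl{2-[(3R,5R)-3,5-dimethyl-5-[(2R,9E,11E)-2-methyl-12-phenyldodeca-9,11-dien-1-yl]-1,2-dioxolan-3-yl]ethoxy}diphenylsilane
Product: 22 2-[(3R,5R)-3,5-dimethyl-5-[(2R,9E,11E)-2-methyl-12-phenyldodeca-9,11-dien-1-yl]-1,2-dioxolan-3-yl]ethan-1-ol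
Conditions: Bu4NF, AcOH (1:1), THF, 0 °C to rt
Reagents that add atoms: none
Why: Fluoride-mediated cleavage of the Si–O bond, buffered with acetic acid so that no free alkoxide is generated near the peroxide; the diene and dioxolane are inert to fluoride.

Step 11
Reactants: 22 2-[(3R,5R)-3,5-dimethyl-5-[(2R,9E,11E)-2-methyl-12-phenyldodeca-9,11-dien-1-yl]-1,2-dioxolan-3-yl]ethan-1-ol
Product: 24 2-[(3S,5R)-3,5-dimethyl-5-[(2R,9E,11E)-2-methyl-12-phenyldodeca-9,11-dien-1-yl]-1,2-dioxolan-3-yl]acetic acid, via dioxolanylacetaldehyde 23 (not isolated)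
Conditions: TEMPO (20 mol%), PhI(OAc)2 (1.2 equiv), CH2Cl2, rt; then t-BuOH/H2O, 2-methylbut-2-ene (excess), NaH2PO4, NaClO2, 0 °C to rt, dark
Reagents that add atoms: sodium chlorite, [Na+].[O-]Cl=O
Why: Oxoammonium (TEMPO/PhI(OAc)2) oxidation of the primary alcohol to aldehyde 23 is followed in the same flask by Pinnick oxidation, with 2-methylbut-2-ene scavenging hypochlorite to protect the diene; neither stage reduces the peroxide, and quaternary C3 cannot epimerise (its descriptor changes from R to S only through CIP priorities).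

Compound list
1 | 7-bromohept-1-ene | C=CCCCCCBr | starting material
2 | (S)-3-bromo-2-methylpropan-1-ol | OC[C@H](C)CBr | starting material
3 | hept-6-enylmagnesium bromide | C=CCCCCC[Mg]Br | intermediate (not isolated)
4 | chloromagnesium (S)-3-bromo-2-methylpropoxide | Cl[Mg]OC[C@H](C)CBr | intermediate (not isolated)
5 | (R)-2-methyldec-9-en-1-ol | OC[C@H](C)CCCCCCC=C | intermediate
6 | (R)-2-methyldec-9-en-1-yl 4-methylbenzenesulfonate | Cc1ccc(cc1)S(=O)(=O)OC[C@H](C)CCCCCCC=C | intermediate
7 | prop-1-en-2-ylmagnesium bromide (isopropenylmagnesium bromide) | C=C(C)[Mg]Br | starting material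
8 | (R)-2,4-dimethyldodeca-1,11-diene | C=C(C)C[C@H](C)CCCCCCC=C | intermediate
9 | 3-methylbut-3-en-1-ol | C=C(C)CCO | starting material
10 | tert-butyl[(3-methylbut-3-en-1-yl)oxy]diphenylsilane | C=C(C)CCO[Si](c1ccccc1)(c1ccccc1)C(C)(C)C | intermediate
11 | carbonyl oxide of 4-(tert-butyldiphenylsilyloxy)butan-2-one | CC(=[O+][O-])CCO[Si](c1ccccc1)(c1ccccc1)C(C)(C)C | intermediate (not isolated)
12 | tert-butyl(3-hydroperoxy-3-methoxybutoxy)diphenylsilane (racemic) | COC(C)(CCO[Si](c1ccccc1)(c1ccccc1)C(C)(C)C)OO | intermediate
13 | tert-butyl{3-methoxy-3-[(triethylsilyl)peroxy]butoxy}diphenylsilane (racemic) | COC(C)(CCO[Si](c1ccccc1)(c1ccccc1)C(C)(C)C)OO[Si](CC)(CC)CC | intermediate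
14 | peroxycarbenium ion from 13 (cationic carbon is the future C3) | C[C+](CCO[Si](c1ccccc1)(c1ccccc1)C(C)(C)C)OO[Si](CC)(CC)CC | intermediate (not isolated)
15 | tertiary C5 carbocation after C3–C4 bond formation (3S,7R) | C=CCCCCCC[C@@H](C)C[C+](C)C[C@@](C)(CCO[Si](c1ccccc1)(c1ccccc1)C(C)(C)C)OO[Si](CC)(CC)CC | intermediate (not isolated)
16 | tert-butyl{2-[(3R,5R)-3,5-dimethyl-5-[(2R)-2-methyldec-9-en-1-yl]-1,2-dioxolan-3-yl]ethoxy}diphenylsilane | C=CCCCCCC[C@@H](C)C[C@]1(C)C[C@@](C)(CCO[Si](c2ccccc2)(c2ccccc2)C(C)(C)C)OO1 | intermediate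
17 | secondary ozonide (3-substituted 1,2,4-trioxolane) of 16, mixture at the trioxolane carbon | C1OOC(O1)CCCCCC[C@@H](C)C[C@]2(C)C[C@@](C)(CCO[Si](c3ccccc3)(c3ccccc3)C(C)(C)C)OO2 | intermediate (not isolated)
18 | (8R)-9-[(3R,5R)-5-{2-[(tert-butyldiphenylsilyl)oxy]ethyl}-3,5-dimethyl-1,2-dioxolan-3-yl]-8-methylnonanal | O=CCCCCCC[C@@H](C)C[C@]1(C)C[C@@](C)(CCO[Si](c2ccccc2)(c2ccccc2)C(C)(C)C)OO1 | intermediate
19 | diethyl [(E)-3-phenylprop-2-en-1-yl]phosphonate | CCOP(=O)(C/C=C/c1ccccc1)OCC | starting material
20 | lithiated phosphonate from 19 | [Li+].CCOP(=O)([CH-]/C=C/c1ccccc1)OCC | intermediate (not isolated)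
21 | tert-butyl{2-[(3R,5R)-3,5-dimethyl-5-[(2R,9E,11E)-2-methyl-12-phenyldodeca-9,11-dien-1-yl]-1,2-dioxolan-3-yl]ethoxy}diphenylsilane | C[C@H](CCCCCC/C=C/C=C/c1ccccc1)C[C@]1(C)C[C@@](C)(CCO[Si](c2ccccc2)(c2ccccc2)C(C)(C)C)OO1 | intermediate
22 | 2-[(3R,5R)-3,5-dimethyl-5-[(2R,9E,11E)-2-methyl-12-phenyldodeca-9,11-dien-1-yl]-1,2-dioxolan-3-yl]ethan-1-ol | C[C@H](CCCCCC/C=C/C=C/c1ccccc1)C[C@]1(C)C[C@@](C)(CCO)OO1 | intermediate
23 | 2-[(3S,5R)-3,5-dimethyl-5-[(2R,9E,11E)-2-methyl-12-phenyldodeca-9,11-dien-1-yl]-1,2-dioxolan-3-yl]acetaldehyde | C[C@H](CCCCCC/C=C/C=C/c1ccccc1)C[C@]1(C)C[C@@](C)(CC=O)OO1 | intermediate (not isolated)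
24 | 2-[(3S,5R)-3,5-dimethyl-5-[(2R,9E,11E)-2-methyl-12-phenyldodeca-9,11-dien-1-yl]-1,2-dioxolan-3-yl]acetic acid | C[C@H](CCCCCC/C=C/C=C/c1ccccc1)C[C@]1(C)C[C@@](C)(CC(=O)O)OO1 | target

Total step count: 11. Longest linear sequence: 8 steps (steps 1–3 then 7–11; the ketal branch, steps 4–6 then 7–11, is equally long).

Steps most likely to fail

Step 7. The cation capture offers little facial discrimination and the C7 centre is too remote to bias it, so the two trans isomers, which differ only in the sense of the ring relative to C7, may not resolve by chromatography at the silyl ether stage. The fallback replaces direct separation by separation through a covalent chiral derivative. After removal of the cis pair, the trans pair is taken through steps 8 to 10, and the fallback sets out from alcohol 22 (obtained as the pair with its ring epimer). Esterification with (S)-2-methoxy-2-phenylacetic acid (DCC, DMAP cat., CH2Cl2, 0 °C) should give 2-[(3R,5R)-3,5-dimethyl-5-[(2R,9E,11E)-2-methyl-12-phenyldodeca-9,11-dien-1-yl]-1,2-dioxolan-3-yl]ethyl (S)-2-methoxy-2-phenylacetate F1 together with its ring epimer. The added stereocentre lies five bonds from C3 and should widen the chromatographic gap and give an NMR reporter for isomer purity. After separation on silica, methanolysis (K2CO3, MeOH, 0 °C) returns to the route at 22 as a single isomer.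

Step 9. Incomplete E selectivity in forming the C14=C15 bond, or loss of the aldehyde by enolisation under the strongly basic conditions, would lower the supply of the E,E-diene. The fallback builds the diene in two stabilised olefinations and sets out from aldehyde 18. A Wittig reaction with (triphenylphosphoranylidene)acetaldehyde (toluene, 60 °C) should give (2E,10R)-11-[(3R,5R)-5-{2-[(tert-butyldiphenylsilyl)oxy]ethyl}-3,5-dimethyl-1,2-dioxolan-3-yl]-10-methylundec-2-enal F2. Horner–Wadsworth–Emmons reaction of this enal with diethyl benzylphosphonate (LiN(SiMe3)2, THF, −78 °C to rt), a combination that is strongly E-selective, returns to the route at 21.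

Step 1. Closure of the bromo alkoxide to the volatile, achiral oxetane, or sluggish coupling of the aggregated alkoxide, would cost material and, if the oxetane were reopened, enantiopurity. The fallback removes the alkoxide by protection and sets out from 2. Silylation (TBSCl, imidazole, CH2Cl2) gives (S)-(3-bromo-2-methylpropoxy)(tert-butyl)dimethylsilane F3. The same Li2CuCl4-catalysed coupling with 3 gives (R)-tert-butyldimethyl[(2-methyldec-9-en-1-yl)oxy]silane F4, and Bu4NF in THF returns to the route at 5.

Further compounds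
F1 | step 7 | 2-[(3R,5R)-3,5-dimethyl-5-[(2R,9E,11E)-2-methyl-12-phenyldodeca-9,11-dien-1-yl]-1,2-dioxolan-3-yl]ethyl (S)-2-methoxy-2-phenylacetate | C[C@H](CCCCCC/C=C/C=C/c1ccccc1)C[C@]1(C)C[C@@](C)(CCOC(=O)[C@@H](OC)c2ccccc2)OO1
F2 | step 9 | (2E,10R)-11-[(3R,5R)-5-{2-[(tert-butyldiphenylsilyl)oxy]ethyl}-3,5-dimethyl-1,2-dioxolan-3-yl]-10-methylundec-2-enal | O=C/C=C/CCCCCC[C@@H](C)C[C@]1(C)C[C@@](C)(CCO[Si](c2ccccc2)(c2ccccc2)C(C)(C)C)OO1
F3 | step 1 | (S)-(3-bromo-2-methylpropoxy)(tert-butyl)dimethylsilane | CC(C)(C)[Si](C)(C)OC[C@H](C)CBr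
F4 | step 1 | (R)-tert-butyldimethyl[(2-methyldec-9-en-1-yl)oxy]silane | CC(C)(C)[Si](C)(C)OC[C@H](C)CCCCCCC=C
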